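**Retrosynthetic overview**

1. Endgame: O10 desilylation, C3 oxidation, and closure of the ten-membered carbocycle at C3–C4 by a Nozaki–Hiyama–Kishi reaction between a (Z)-C4 vinyl iodide and a C3 epoxy aldehyde (both C3 epimers converge on oxidation).
2. Key disconnection: C7–C11 of the γ-lactone. One flask joins three components: the C6 (diethoxyphosphoryl)acetate of an erythro 7,8-epoxy alcohol, formaldehyde (C13) and isobutyric anhydride (8-O-acyl).
3. Enabling feature: in the trans-fused α-methylene-γ-butyrolactone (O–C6–C7–C11–C12) the ring oxygen sits on C6 and the C8–O bond is anti to the C7–C11 bond. This is the pattern left by back-side 5-exo opening of a trans-7,8-oxirane by a C11 carbanion tethered through O6.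
4. The epoxy alcohol comes from ligand-controlled alkenylzinc addition of a C7–C10/C1–C3 alkyne to (Z)-3-iodobut-2-enal (C4–C6, C15), then matched Sharpless epoxidation (C7, C8). The alkyne carries C10 from (S)-2-methylglycidol and the 1,2-oxirane from a first Sharpless epoxidation.
5. Ring order: 1,2-oxirane, then 7,8-oxirane (temporary), then γ-lactone (key step), then ten-membered carbocycle.

Key step: step 13

Remark: (S)-2-methylglycidol (1) is taken as a purchasable single enantiomer.
Locants C1–C15 in names are the germacrane locants of the target (C1/C2 oxirane, C3 ketone, C4=C5 with methyl C15, C6 lactone oxygen, C7, C8 ester oxygen, C9, C10 carbinol with methyl C14, C11=C13, C12 lactone carbonyl). Descriptors at C2, C6 and C7 change along the route only through CIP rank changes, except for the real inversion at C7 in step 13.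

**Route**

Step 1
Reactants: 1 (S)-2-methylglycidol; 2 lithium acetylide–ethylenediamine complex
Product: 3 (2R)-2-methylpent-4-yne-1,2-diol
Conditions: LiC≡CH·H2NCH2CH2NH2 (3 equiv), DMSO, 0 °C → rt; aq. NH4Cl
Reagents that add atoms: lithium acetylide–ethylenediamine complex, [Li]C#C.NCCN
Why: SN2 opening of the 2,2-disubstituted oxirane by acetylide at its CH2 carbon leaves the quaternary carbinol centre (future C10, R) untouched and delivers the C7≡C8 alkyne with C9.

Step 2
Reactants: 3 (2R)-2-methylpent-4-yne-1,2-diol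
Product: 4 (2R)-2-methyl-1,2-bis(triethylsilyloxy)pent-4-yne
Conditions: Et3SiOTf, 2,6-lutidine, CH2Cl2, −78 → 0 °C
Reagents that add atoms: triethylsilyl trifluoromethanesulfonate, CC[Si](CC)(CC)OS(=O)(=O)C(F)(F)F
Why: Silyl ether formation with the silyl triflate protects both hydroxyls, the tertiary C10–O ether being kept to the last step.

Step 3
Reactants: 4 (2R)-2-methyl-1,2-bis(triethylsilyloxy)pent-4-yne
Product: 5 (2R)-2-methyl-2-(triethylsilyloxy)pent-4-ynal
Conditions: (COCl)2, DMSO, CH2Cl2, −78 → −40 °C; Et3N, −78 → 0 °C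
Reagents that add atoms: none
Why: Swern oxidation cleaves and oxidises a primary triethylsilyl ether directly to the aldehyde while the tertiary silyl ether is inert, so no separate deprotection is needed.

Step 4
Reactants: 5 (2R)-2-methyl-2-(triethylsilyloxy)pent-4-ynal; 6 ethyl (triphenylphosphoranylidene)acetate
Product: 7 ethyl (2E,4R)-4-methyl-4-(triethylsilyloxy)hept-2-en-6-ynoate
Conditions: Ph3P=CHCO2Et, toluene, 80 °C
Reagents that add atoms: ethyl (triphenylphosphoranylidene)acetate, CCOC(=O)C=P(c1ccccc1)(c1ccccc1)c1ccccc1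
Why: Wittig olefination of the non-enolisable aldehyde with a stabilised ylide should give the (E)-enoate, the future C1=C2 bond.

Step 5
Reactants: 7 ethyl (2E,4R)-4-methyl-4-(triethylsilyloxy)hept-2-en-6-ynoate
Product: 8 (2E,4R)-4-methyl-4-(triethylsilyloxy)hept-2-en-6-yn-1-ol
Conditions: iBu2AlH, CH2Cl2, −78 °C; aq. potassium sodium tartrate
Reagents that add atoms: none
Why: iBu2AlH 1,2-reduction of the enoate gives the (E)-allylic alcohol without touching alkyne or silyl ether.

Step 6
Reactants: 8 (2E,4R)-4-methyl-4-(triethylsilyloxy)hept-2-en-6-yn-1-ol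
Product: 9 [(2S,3R)-3-[(2R)-2-(triethylsilyloxy)pent-4-yn-2-yl]oxiran-2-yl]methanol
Conditions: Ti(OiPr)4 (cat.), L-(+)-diethyl tartrate (cat.), tBuOOH, 4 Å MS, CH2Cl2, −20 °C
Reagents that add atoms: tert-butyl hydroperoxide, CC(C)(C)OO
Why: Sharpless asymmetric epoxidation under reagent control: the L-(+)-tartrate catalyst should deliver oxygen to the face of the (E)-allylic alcohol that gives the trans-oxirane with 1R,2S configuration (2S,3R in oxirane locants), the sense known for (E)-2-alken-1-ols.

Step 7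
Reactants: 9 [(2S,3R)-3-[(2R)-2-(triethylsilyloxy)pent-4-yn-2-yl]oxiran-2-yl]methanol
Product: 10 triethyl{[(2S,3R)-3-[(2R)-2-(triethylsilyloxy)pent-4-yn-2-yl]oxiran-2-yl]methoxy}silane (alkyne fragment C7–C10/C1–C3)
Conditions: Et3SiCl, imidazole, CH2Cl2, 0 °C
Reagents that add atoms: chlorotriethylsilane, CC[Si](Cl)(CC)CC
Why: Silylation of the primary alcohol as the triethylsilyl ether, chosen because step 14 oxidises this ether directly.

Step 8
Reactants: 11 but-2-yn-1-ol
Product: 12 (2Z)-3-iodobut-2-en-1-ol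
Conditions: NaAlH2(OCH2CH2OCH3)2, THF, 0 °C → rt; EtOAc; I2, −78 → 0 °C
Reagents that add atoms: iodine, II
Why: Hydroxyl-directed trans-hydroalumination of the propargylic alcohol puts aluminium on C3 cis to CH2O, and iodinolysis with retention gives the (Z)-vinyl iodide that fixes the later (4Z) geometry.

Step 9
Reactants: 12 (2Z)-3-iodobut-2-en-1-ol
Product: 13 (2Z)-3-iodobut-2-enal
Conditions: MnO2, CH2Cl2, rt, dark
Reagents that add atoms: none
Why: MnO2 oxidation of the allylic alcohol gives the enal under neutral conditions that should keep the (Z) geometry.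

Step 10
Reactants: 10 alkyne fragment; 13 (2Z)-3-iodobut-2-enal
Product: 16 (6S)-bis-allylic alcohol (2Z,4S,5E,8R)-2-iodo-8-{(2R,3S)-3-[(triethylsilyloxy)methyl]oxiran-2-yl}-8-(triethylsilyloxy)nona-2,5-dien-4-ol, via alkenyl(dicyclohexyl)borane 14 (not isolated), via alkenyl(methyl)zinc 15 (not isolated)
Conditions: Cy2BH, toluene, 0 °C → rt; Me2Zn, −78 °C; (−)-MIB [(2S)-3-exo-morpholinoisoborneol, 5 mol %]; 13, −20 °C; aq. NH4Cl
Reagents that add atoms: none
Why: Syn hydroboration of the terminal alkyne, boron-to-zinc exchange and amino-alcohol-catalysed 1,2-addition of the alkenylzinc to the enal (catalytic asymmetric alkenylation) should give the (7E)-allylic alcohol, C6 being set by the ligand, whose established sense of induction should give the 6S carbinol.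

Step 11
Reactants: 16 (6S)-bis-allylic alcohol
Product: 17 erythro epoxy alcohol (6-OH, trans-7,8-oxirane; 1R,2S,6R,7R,8R,10R; 4Z)
Conditions: Ti(OiPr)4, D-(−)-diisopropyl tartrate, tBuOOH, 4 Å MS, CH2Cl2, −20 °C
Reagents that add atoms: tert-butyl hydroperoxide, CC(C)(C)OO
Why: Sharpless epoxidation of the secondary allylic alcohol in its matched, erythro-selective sense: the D-(−)-tartrate catalyst should epoxidise the (E)-C7=C8 bond of the 6S alcohol to the trans-(7R,8R)-oxirane, while the cis-substituted, electron-poor iodoalkene on the other side of the carbinol is not epoxidised.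

Step 12
Reactants: 17 erythro epoxy alcohol; 18 2-(diethoxyphosphoryl)acetic acid
Product: 19 6-O-[2-(diethoxyphosphoryl)acetyl] ester of 17 (1R,2S,6R,7S,8R,10R; 4Z)
Conditions: DCC, DMAP (cat.), CH2Cl2, 0 °C → rt
Reagents that add atoms: 2-(diethoxyphosphoryl)acetic acid, CCOP(=O)(OCC)CC(=O)O
Why: Steglich esterification attaches the C11–C12 unit to O6 without touching any stereocentre.

Step 13
Reactants: 19 epoxy phosphonoacetate; 20 formaldehyde (as paraformaldehyde); 21 2-methylpropanoic anhydride
Product: 24 iodo-seco α-methylene-γ-lactone 8-isobutyrate (1R,2S,6S,7R,8R,10R; 4Z), via hydroxy phosphono lactone 22 (not isolated), via hydroxy methylene lactone 23 (not isolated)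
Conditions: KOtBu (1.05 equiv), THF, 0 → 40 °C; (CH2O)n, 0 °C → rt; (iPrCO)2O, DMAP, Et3N, rt
Reagents that add atoms: formaldehyde (as paraformaldehyde), C=O; 2-methylpropanoic anhydride, CC(C)C(=O)OC(=O)C(C)C
Why: Proposed new method: KOtBu forms the phosphonate-stabilised carbanion at C11, which opens the trans-7,8-oxirane at C7 from the back side; proton transfer from C11–H to the C8 alkoxide regenerates the carbanion, which undergoes Horner–Wadsworth–Emmons methylenation with formaldehyde, and the free 8-OH is then acylated in the same flask, the closest known reaction types being the telescoped intramolecular Michael addition/Horner–Wadsworth–Emmons olefination of phosphonoacetates of γ-hydroxy enones, the opening of oxiranes by phosphonoacetate anions followed by methylenation, and the 5-exo opening of 2,3-epoxy alcohol carbamates at the proximal carbon. The γ-lactone ring (O–C6–C7–C11–C12) closes in the 5-exo-tet mode. C7 is set by SN2 inversion of the oxirane carbon to the trans-fused 7R centre, C8 keeps the oxirane oxygen and its configuration from step 11, C6 is untouched and C11 becomes sp2. The step needs attack at C7 and not at C8 (6-endo) or at the distal 1,2-oxirane, and C- not O-alkylation: the erythro array places the ester oxygen on C6 anti to the C7–O bond in the extended conformer so that only C7 is reached collinearly through a five-membered transition state, the 1,2-oxirane would require a nine-membered ring, and the soft carbanion alkylates at carbon. Migration of the phosphoryl group to O8 (the path to cyclopropanes at high temperature) is not expected at or below 40 °C because the alkoxide is quenched by the more acidic C11–H.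

Step 14
Reactants: 24 iodo-seco α-methylene-γ-lactone 8-isobutyrate
Product: 25 epoxy aldehyde (C3 aldehyde; 1R,2R,6S,7R,8R,10R; 4Z)
Conditions: (COCl)2, DMSO, CH2Cl2, −78 → −40 °C; Et3N, −78 → 0 °C
Reagents that add atoms: none
Why: Swern oxidation of the primary triethylsilyl ether directly to the α,β-epoxy aldehyde, the tertiary silyl ether, lactone, ester and vinyl iodide being inert.

Step 15
Reactants: 25 epoxy aldehyde
Product: 26 macrocyclic C3 carbinol (both C3 epimers; 1R,2S,6R,7R,8R,10R; 4Z)
Conditions: CrCl2 (excess), NiCl2 (cat.), DMSO/THF, rt, high dilution (slow addition)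
Reagents that add atoms: none
Why: Nozaki–Hiyama–Kishi reaction: the alkenylchromium species formed from the (Z)-vinyl iodide with retention should add chemoselectively to the aldehyde and close the ten-membered ring at C3–C4, the configuration of the new C3 carbinol being irrelevant because step 16 removes it.

Step 16
Reactants: 26 macrocyclic C3 carbinol
Product: 27 10-O-triethylsilyl ether of the target (1R,2R,6R,7R,8R,10R; 4Z)
Conditions: Dess–Martin periodinane, NaHCO3, CH2Cl2, 0 °C → rt
Reagents that add atoms: none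
Why: Dess–Martin oxidation of the allylic, α-epoxy carbinol gives the (Z)-enone and converges both C3 epimers.

Step 17
Reactants: 27 10-O-triethylsilyl ether of the target
Product: 28 target, CNP0273626.1 (1R,2R,6R,7R,8R,10R; 4Z)
Conditions: HF·pyridine, pyridine, THF, 0 °C → rt
Reagents that add atoms: none
Why: Fluoride-mediated silyl ether cleavage under pyridine-buffered conditions should free the tertiary 10-OH without opening the oxirane or adding to the enone and the α-methylene lactone.

**Compound list**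

1 | (S)-2-methylglycidol, [(2S)-2-methyloxiran-2-yl]methanol | C[C@]1(CO)CO1 | starting material
2 | lithium acetylide–ethylenediamine complex | [Li]C#C.NCCN | starting material
3 | (2R)-2-methylpent-4-yne-1,2-diol | C#CC[C@@](C)(O)CO | intermediate
4 | (2R)-2-methyl-1,2-bis(triethylsilyloxy)pent-4-yne | C#CC[C@@](C)(O[Si](CC)(CC)CC)CO[Si](CC)(CC)CC | intermediate
5 | (2R)-2-methyl-2-(triethylsilyloxy)pent-4-ynal | C#CC[C@@](C)(O[Si](CC)(CC)CC)C=O | intermediate
6 | ethyl (triphenylphosphoranylidene)acetate | CCOC(=O)C=P(c1ccccc1)(c1ccccc1)c1ccccc1 | starting material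
7 | ethyl (2E,4R)-4-methyl-4-(triethylsilyloxy)hept-2-en-6-ynoate | C#CC[C@@](C)(O[Si](CC)(CC)CC)/C=C/C(=O)OCC | intermediate
8 | (2E,4R)-4-methyl-4-(triethylsilyloxy)hept-2-en-6-yn-1-ol | C#CC[C@@](C)(O[Si](CC)(CC)CC)/C=C/CO | intermediate
9 | [(2S,3R)-3-[(2R)-2-(triethylsilyloxy)pent-4-yn-2-yl]oxiran-2-yl]methanol (1R,2S,10R) | C#CC[C@@](C)(O[Si](CC)(CC)CC)[C@@H]1O[C@H]1CO | intermediate
10 | triethyl{[(2S,3R)-3-[(2R)-2-(triethylsilyloxy)pent-4-yn-2-yl]oxiran-2-yl]methoxy}silane, alkyne fragment C7–C10/C1–C3 | C#CC[C@@](C)(O[Si](CC)(CC)CC)[C@@H]1O[C@H]1CO[Si](CC)(CC)CC | intermediate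
11 | but-2-yn-1-ol | CC#CCO | starting material
12 | (2Z)-3-iodobut-2-en-1-ol | OC/C=C(/C)I | intermediate
13 | (2Z)-3-iodobut-2-enal | O=C/C=C(/C)I | intermediate
14 | (7E)-alkenyl(dicyclohexyl)borane from 10, boron on C7 (1R,2S,10R) | C1CCCCC1B(/C=C/C[C@@](C)(O[Si](CC)(CC)CC)[C@@H]2O[C@H]2CO[Si](CC)(CC)CC)C1CCCCC1 | intermediate
15 | (7E)-alkenyl(methyl)zinc from 14, zinc on C7 (1R,2S,10R) | C[Zn]/C=C/C[C@@](C)(O[Si](CC)(CC)CC)[C@@H]1O[C@H]1CO[Si](CC)(CC)CC | intermediate
16 | (2Z,4S,5E,8R)-2-iodo-8-{(2R,3S)-3-[(triethylsilyloxy)methyl]oxiran-2-yl}-8-(triethylsilyloxy)nona-2,5-dien-4-ol (1R,2S,6S,10R; 4Z,7E) | O[C@@H](/C=C/C[C@@](C)(O[Si](CC)(CC)CC)[C@@H]1O[C@H]1CO[Si](CC)(CC)CC)/C=C(/C)I | intermediate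
17 | erythro epoxy alcohol: open chain C4–C10/C1–C3 with (4Z)-4-iodo-4-ene, 6-OH, trans-7,8-oxirane, 10-OSiEt3, trans-1,2-oxirane, 3-OSiEt3 (1R,2S,6R,7R,8R,10R) | O[C@@H]([C@H]1O[C@@H]1C[C@@](C)(O[Si](CC)(CC)CC)[C@@H]2O[C@H]2CO[Si](CC)(CC)CC)/C=C(/C)I | intermediate
18 | 2-(diethoxyphosphoryl)acetic acid | CCOP(=O)(OCC)CC(=O)O | starting material
19 | 6-O-[2-(diethoxyphosphoryl)acetyl] ester of 17 (1R,2S,6R,7S,8R,10R; 4Z) | CCOP(=O)(OCC)CC(=O)O[C@@H]([C@H]1O[C@@H]1C[C@@](C)(O[Si](CC)(CC)CC)[C@@H]2O[C@H]2CO[Si](CC)(CC)CC)/C=C(/C)I | intermediate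
20 | formaldehyde (used as paraformaldehyde) | C=O | starting material
21 | 2-methylpropanoic (isobutyric) anhydride | CC(C)C(=O)OC(=O)C(C)C | starting material
22 | trans-fused 6,12-lactone with 11-(diethoxyphosphoryl) group and free 8-OH, present as its potassium C11 carbanion (1R,2S,6S,7R,8R,10R; 4Z) | CCOP(=O)(OCC)C1C(=O)O[C@H](/C=C(/C)I)[C@H]1[C@H](O)C[C@@](C)(O[Si](CC)(CC)CC)[C@@H]2O[C@H]2CO[Si](CC)(CC)CC | intermediate
23 | trans-fused α-methylene-γ-lactone with free 8-OH (1R,2S,6S,7R,8R,10R; 4Z) | C=C1C(=O)O[C@H](/C=C(/C)I)[C@H]1[C@H](O)C[C@@](C)(O[Si](CC)(CC)CC)[C@@H]2O[C@H]2CO[Si](CC)(CC)CC | intermediate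
24 | iodo-seco α-methylene-γ-lactone 8-isobutyrate: (4Z)-4-iodo-4-ene, 6,12-olide, 8-O-isobutyryl, 10-OSiEt3, trans-1,2-oxirane, 3-OSiEt3 (1R,2S,6S,7R,8R,10R) | C=C1C(=O)O[C@H](/C=C(/C)I)[C@H]1[C@H](OC(=O)C(C)C)C[C@@](C)(O[Si](CC)(CC)CC)[C@@H]2O[C@H]2CO[Si](CC)(CC)CC | intermediate
25 | epoxy aldehyde: 24 with C3 as aldehyde (1R,2R,6S,7R,8R,10R; 4Z) | C=C1C(=O)O[C@H](/C=C(/C)I)[C@H]1[C@H](OC(=O)C(C)C)C[C@@](C)(O[Si](CC)(CC)CC)[C@@H]2O[C@H]2C=O | intermediate
26 | macrocyclic C3 carbinol, 3-hydroxy-3-deoxo-10-O-triethylsilyl target, both C3 epimers (1R,2S,6R,7R,8R,10R; 4Z) | C=C1C(=O)O[C@@H]2/C=C(/C)C(O)[C@@H]3O[C@H]3[C@](C)(O[Si](CC)(CC)CC)C[C@@H](OC(=O)C(C)C)[C@@H]12 | intermediate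
27 | 10-O-triethylsilyl ether of the target (1R,2R,6R,7R,8R,10R; 4Z) | C=C1C(=O)O[C@@H]2/C=C(/C)C(=O)[C@@H]3O[C@H]3[C@](C)(O[Si](CC)(CC)CC)C[C@@H](OC(=O)C(C)C)[C@@H]12 | intermediate
28 | CNP0273626.1: (4Z)-1,2-epoxy-10-hydroxy-8-isobutyryloxy-3-oxogermacra-4,11(13)-dien-6,12-olide (1R,2R,6R,7R,8R,10R) | C=C1C(=O)O[C@@H]2/C=C(/C)C(=O)[C@@H]3O[C@H]3[C@](C)(O)C[C@@H](OC(=O)C(C)C)[C@@H]12 | target

**Step count and risks**

Total step count: 17. Longest linear sequence: 15 steps (steps 1–7 and 10–17); steps 8–9 form the short branch.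

Steps most likely to fail:

1. Step 13 (Proposed new method). The stabilised carbanion may be too weak a nucleophile for the flanked oxirane or open it in the 6-endo sense. After ring closure the free 8-hydroxyl may trans-lactonise or be captured by excess formaldehyde before it is acylated. The fallback uses known reaction types only, sets out from 17 and returns at 24.
   - Dess–Martin oxidation of 17 should give the 7,8-epoxy enone F1.
   - SmI2 in THF/MeOH at low temperature should cleave the C7–O bond of the α,β-epoxy ketone to the β-hydroxy ketone F2, leaving C8 untouched.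
   - Evans–Tishchenko reduction with isobutyraldehyde and catalytic SmI2 should deliver hydride intramolecularly to C6 and give the anti-6,8-diol 8-isobutyrate F3, with the ester already on O8 and the 6-OH in the required configuration.
   - Steglich esterification with 18 should give the phosphonoacetate F4, and diazo transfer (4-acetamidobenzenesulfonyl azide, DBU) the diazophosphonoacetate F5.
   - Rh2(O2CC7H15)4-catalysed intramolecular carbene 1,5-C–H insertion into the C7 methylene should form the same C7–C11 bond and give the α-phosphono lactone F6, with the C6 and C7 substituents expected trans. F6 is methylenated in the same flask with KOtBu/paraformaldehyde to 24.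
   - The fallback's own risk is competing cyclopropanation of the C4=C5 iodoalkene.

2. Step 15. Intermolecular coupling may outrun closure of the strained ten-membered ring, and divalent chromium may reduce the α,β-epoxy aldehyde before the alkenylchromium species adds. The fallback sets out from 25 and returns at 27, bypassing 26 and step 16.
   - Pinnick oxidation (NaClO2, NaH2PO4, 2-methylbut-2-ene) should give the epoxy acid F7.
   - Iodine–tin exchange with Me3SnSnMe3 and Pd(PPh3)4 should give the (Z)-vinylstannane acid F8 with retention.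
   - 1-Chloro-N,N,2-trimethylprop-1-en-1-amine should convert F8 under neutral conditions into the acid chloride F9, which is not isolated.
   - Intramolecular acylative Stille coupling (Pd2(dba)3, tri(2-furyl)phosphine, high dilution) should close the ring at C3–C4 directly at the enone oxidation level.

3. Step 10. Facial selectivity at C6 may be poor with the small conjugated (Z)-β-iodo enal, and the enal may isomerise under the Lewis-acidic conditions. The fallback sets out from 10 and 13 and returns at 17.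
   - Hydrozirconation of 10 with Cp2Zr(H)Cl, transmetalation with Me2Zn and addition to 13 without chiral ligand should give 16 together with its C6 epimer F10.
   - The mixture is submitted to step 11, where the D-(−)-tartrate catalyst should epoxidise only the matched 16 (Sharpless kinetic resolution through the erythro pathway) to 17.
   - F10 should remain unepoxidised and is separated.

Further compounds
F1 | step 13 | 6-oxo analogue of 17: (4Z)-4-iodo-4-en-6-one with trans-7,8-oxirane (1R,2S,7S,8R,10R) | O=C([C@H]1O[C@@H]1C[C@@](C)(O[Si](CC)(CC)CC)[C@@H]2O[C@H]2CO[Si](CC)(CC)CC)/C=C(/C)I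
F2 | step 13 | 8-hydroxy-6-ketone with C7 methylene (1R,2S,8R,10R; 4Z) | O=C(C[C@H](O)C[C@@](C)(O[Si](CC)(CC)CC)[C@@H]1O[C@H]1CO[Si](CC)(CC)CC)/C=C(/C)I
F3 | step 13 | anti-6,8-diol 8-isobutyrate with free 6-OH (1R,2S,6S,8S,10R; 4Z) | O[C@@H](C[C@H](OC(=O)C(C)C)C[C@@](C)(O[Si](CC)(CC)CC)[C@@H]1O[C@H]1CO[Si](CC)(CC)CC)/C=C(/C)I
F4 | step 13 | 6-O-[2-(diethoxyphosphoryl)acetyl] ester of F3 | CCOP(=O)(OCC)CC(=O)O[C@@H](C[C@H](OC(=O)C(C)C)C[C@@](C)(O[Si](CC)(CC)CC)[C@@H]1O[C@H]1CO[Si](CC)(CC)CC)/C=C(/C)I
F5 | step 13 | 6-O-[2-diazo-2-(diethoxyphosphoryl)acetyl] ester of F3 | CCOP(=O)(OCC)C(=[N+]=[N-])C(=O)O[C@@H](C[C@H](OC(=O)C(C)C)C[C@@](C)(O[Si](CC)(CC)CC)[C@@H]1O[C@H]1CO[Si](CC)(CC)CC)/C=C(/C)I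
F6 | step 13 | 11-(diethoxyphosphoryl) trans-fused lactone 8-isobutyrate, the phosphono analogue of 24 (1R,2S,6S,7R,8R,10R; 4Z) | CCOP(=O)(OCC)C1C(=O)O[C@H](/C=C(/C)I)[C@H]1[C@H](OC(=O)C(C)C)C[C@@](C)(O[Si](CC)(CC)CC)[C@@H]2O[C@H]2CO[Si](CC)(CC)CC
F7 | step 15 | C3 carboxylic acid from 25 (1R,2R,6S,7R,8R,10R; 4Z) | C=C1C(=O)O[C@H](/C=C(/C)I)[C@H]1[C@H](OC(=O)C(C)C)C[C@@](C)(O[Si](CC)(CC)CC)[C@@H]2O[C@H]2C(=O)O
F8 | step 15 | F7 with trimethylstannyl in place of iodine on C4 (4Z) | C=C1C(=O)O[C@H](/C=C(/C)[Sn](C)(C)C)[C@H]1[C@H](OC(=O)C(C)C)C[C@@](C)(O[Si](CC)(CC)CC)[C@@H]2O[C@H]2C(=O)O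
F9 | step 15 | C3 acid chloride of F8 | C=C1C(=O)O[C@H](/C=C(/C)[Sn](C)(C)C)[C@H]1[C@H](OC(=O)C(C)C)C[C@@](C)(O[Si](CC)(CC)CC)[C@@H]2O[C@H]2C(=O)Cl
F10 | step 10 | C6 epimer of 16 (1R,2S,6R,10R; 4Z,7E) | O[C@H](/C=C/C[C@@](C)(O[Si](CC)(CC)CC)[C@@H]1O[C@H]1CO[Si](CC)(CC)CC)/C=C(/C)I
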